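The slowness of the ash run after about 12 min was my starting point: elm repeats that charge and runs to 56 min, and I wanted to know what the later minutes could still add.

| flask | substrate | partner | time |
|---|---|---|---|
| ash | 0.0500 M | 0.0750 M |  |
| birch | 0.0200 M | 0.0450 M |  |
| larch | 0.150 M | 0.0750 M |  |
| elm | 0.0500 M | 0.0750 M | 56 min |

| run | time / min | [target] / M |
|---|---|---|
| ash run | 4.0 | 0.0067 |
| ash run | 8.0 | 0.0128 |
| ash run | 12 | 0.0166 |
| ash run | 16 | 0.0172 |
| ash run | 20 | 0.0185 |
| ash run | 24 | 0.0215 |
| ash run | 28 | 0.0186 |
| birch run | 4.0 | 0.0038 |
| birch run | 8.0 | 0.0048 |
| birch run | 12 | 0.0078 |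
| birch run | 16 | 0.0067 |
| birch run | 20 | 0.0075 |
| birch run | 24 | 0.0069 |
| birch run | 28 | 0.0066 |
| larch run | 4.0 | 0.0198 |
| larch run | 8.0 | 0.0306 |
| larch run | 12 | 0.0363 |
| larch run | 16 | 0.0399 |
| larch run | 20 | 0.0406 |
| larch run | 24 | 0.0417 |
| larch run | 28 | 0.0419 |

(each reading ± 8 × 10⁻⁴ M)

- Overall: substrate + partner -> target.
- Constant volume, constant temperature.
- What is held in complexes is read along with the free species.
- "The second partner" is partner.
- An order is taken over about fifteen percent of the charge, up and down.

1. how the opening rate goes with [substrate] round the charge of the ash run: the exponent of the rate at two percent of substrate gone to target (one fixed amount of target, the same in the runs compared)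
2. how the opening rate goes with [partner] round the charge of the ash run: the exponent of the rate at two percent of substrate gone to target
3. target in the elm run at 56 min, as a share of the substrate charged

I read the clock from larch, whose climb stood highest above the scatter. Its gain from 8.0 min to 16 min was 0.304 of its gain over the first 8.0 min. That gave 6.72 min, which I called the fading time τ, the time over which the target still to come falls to 0.368 of itself.

From above, elm could not pass its 0.0500 M of substrate, the limiting reagent, which was smaller than the 0.0750 M of partner, since each target takes one substrate. From below, the last 3 ash readings averaged 0.01953 M, and I assumed that this amount stayed made. To tighten the top, I asked what τ left to come after their middle time, 24 min: a fraction 0.0281 of the level. That lifted the mean to a level of 40.2% of the charge. Allowing 2 standard deviations of the mean each way, my bracket for elm ran from 37.2% to 42.0%. I left the orders open, since the rate asked stands at 0.00100 M of target, less than the first ash reading of 0.0067 M.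

The forecast, which said “this is one equilibrium”, gave orders of 0.9 and 0.2 and 39.8% for elm.

The simulation gave orders of 0.68 in substrate and 0.33 in partner, and 40.1% for elm.

    substrate → intermediate (0.1308 min⁻¹)
    intermediate + partner → target (19.02 M⁻¹ min⁻¹)
    intermediate → side product (0.5004 min⁻¹)
    2 partner ⇌ idle reagent dimer, settled at all times (34.60 M⁻¹)
    2 substrate → homo dimer (0.5328 M⁻¹ min⁻¹)

At 56 min, elm stood at 8.33 of my estimated fading times, and its 40.1% lay inside my bracket. In birch, τ from larch and a level of 0.007202 M put a quarter of the charge at 7.96 min, and the flask took 9.00 min. Elm's level stood low partly because of the association of 2 partner to idle reagent dimer: the elm run without it gave 58.1% against 40.1%.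

The readings were computed for an exercise; the scatter is artificial.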